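**Retrosynthetic overview** (locants: C1 = ring C=O, C2 = methyl-bearing oxirane carbon, C3 = oxirane CH, C4 = CH2, C5 = side-chain-bearing carbon, C6 = angelate-bearing carbon, C1′ = side-chain carbinol)
1. Target ⇐ α-oxygenation of the C1 ketone at C6 anti to C5 and two angeloylations; C1′ and the exomethylene ⇐ Nozaki–Hiyama–Kishi coupling of a C5 alkenyl triflate (from a C5 acetyl group) with 4-methylpent-3-enal.
2. C5–H ⇐ a C5,C5-dicarboxylate: the carboxyl cis to O-1 is locked as a bridged γ-lactone (it becomes the side-chain carbon), the other is excised at the bridgehead.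
3. Key disconnection: C4–C5 and C2–C3 (plus C3–O) in one operation from acyclic keto-malonate 6 and diphenyl(vinyl)sulfonium triflate 7 (Michael addition, then intramolecular sulfonium-ylide epoxidation). The enabling feature is the oxirane fused at C2–C3, whose oxygen sits on the methyl-bearing C2 next to the C3H–C4H2 unit: C2 is a masked methyl-ketone carbonyl, C3–C4 are the two vinyl carbons and C5 can be a malonate carbon.
4. Ring order: cyclohexane, then oxirane (both in step 4), then the temporary lactone (step 5, opened in step 8).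

Key step: step 4

Remark: (S)-2-hydroxybut-3-en-1-yl tosylate is taken as a catalogue chiral building block; its carbinol carbon becomes C1, relays all ring stereochemistry and is finally oxidised to the ketone.

Step 1
Reactants: 1 (S)-2-hydroxybut-3-en-1-yl 4-methylbenzenesulfonate
Product: 2 (S)-2-[(tert-butyldimethylsilyl)oxy]but-3-en-1-yl 4-methylbenzenesulfonate
Conditions: t-BuMe2SiOTf, 2,6-lutidine, CH2Cl2, −78 → 0 °C
Reagents that add atoms: tert-butyldimethylsilyl triflate, CC(C)(C)[Si](C)(C)OS(=O)(=O)C(F)(F)F
Why: O-silylation of the secondary alcohol with a silyl triflate and a hindered base is fast at low temperature and touches neither the stereocentre nor the primary tosylate.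

Step 2
Reactants: 2 (S)-silyloxy tosylate; 3 dibenzyl malonate
Product: 5 dibenzyl (R)-2-{2-[(tert-butyldimethylsilyl)oxy]but-3-en-1-yl}malonate, via sodium dibenzyl malonate 4 (not isolated)
Conditions: NaH, THF/DMF 1:1, 0 °C; then 2, 65 °C
Reagents that add atoms: dibenzyl malonate (3), O=C(CC(=O)OCc1ccccc1)OCc1ccccc1
Why: Malonic ester alkylation (SN2 of the soft malonate anion at the primary tosylate) leaves the neighbouring silyloxy stereocentre untouched (the descriptor changes to R only through priorities).

Step 3
Reactants: 5 alkenyl malonate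
Product: 6 dibenzyl (R)-2-{2-[(tert-butyldimethylsilyl)oxy]-3-oxobutyl}malonate
Conditions: PdCl2(Quinox) (Quinox = 2-(4,5-dihydrooxazol-2-yl)quinoline, 5 mol %), AgSbF6 (12.5 mol %), 70 % aq. t-BuOOH, CH2Cl2, 0 °C → rt
Reagents that add atoms: tert-butyl hydroperoxide, CC(C)(C)OO
Why: Wacker-type oxidation with the cationic quinoline–oxazoline complex of divalent palladium and t-BuOOH should convert the protected allylic alcohol into the methyl ketone with catalyst-controlled Markovnikov selectivity and without erosion of the allylic stereocentre, benzyl esters and silyl ether being inert.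

Step 4
Reactants: 6 keto-malonate; 7 diphenyl(vinyl)sulfonium trifluoromethanesulfonate
Product: 11 dibenzyl 1-[(tert-butyldimethylsilyl)oxy]-2,3-epoxy-2-methylcyclohexane-5,5-dicarboxylate (silyloxy group cis to the epoxide oxygen), via malonate carbanion 8 (not isolated), via sulfonium ylide 9 (not isolated), via betaine 10 (not isolated)
Conditions: DBU (1.5 equiv), CH2Cl2, 0 °C → rt
Reagents that add atoms: diphenyl(vinyl)sulfonium triflate (7), C=C[S+](c1ccccc1)c1ccccc1.[O-]S(=O)(=O)C(F)(F)F
Why: DBU deprotonates the malonate C–H (the only soft acidic site) to 8, which adds in Michael fashion to the vinylsulfonium salt (C5–C4 bond) and so generates ylide 9 at C3; the ylide carbon adds to the methyl ketone (C3–C2 bond, betaine 10) and the alkoxide expels Ph2S to close the oxirane. The closest known reaction type is the epoxy-annulation of ketone-tethered sulfonamide, alcohol and malonate nucleophiles with diphenyl(vinyl)sulfonium triflate, an intramolecular Corey–Chaykovsky epoxidation. The cyclohexane closes by 6-exo-trig attack of the ylide carbon on the ketone carbonyl, the oxirane by 3-exo-tet displacement at C3 with O− and S+ antiperiplanar (trans-diaxial). C2 is controlled by the C1 silyloxy stereocentre: in the chair transition state the polar Felkin–Anh arrangement (C1–O anti to the forming C3–C2 bond, the ring CH2 next to the carbonyl oxygen, H next to CH3) places OSi and CH3 equatorial and O− axial, which should put the epoxide oxygen cis to O-1, and C3 follows from the antiperiplanar closure. The step needs alkylation at the malonate carbon rather than at the ketone enolate and no cyclopropanation, secured because the malonate is by far the most acidic site and C5 is quaternary after the Michael addition, and it needs closure onto the ketone only, secured because the esters are inert to the ylide and the ketone is the one carbonyl reachable through a six-membered transition state.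

Step 5
Reactants: 11 epoxy silyl ether
Product: 13 benzyl 3,4-epoxy-4-methyl-7-oxo-6-oxabicyclo[3.2.1]octane-1-carboxylate (epoxide oxygen on the face of the lactone bridge), via hydroxy diester 12 (not isolated)
Conditions: Bu4NF, THF, 0 °C → rt
Reagents that add atoms: none
Why: Fluoride desilylation frees the C1 alkoxide, which lactonises (transesterification) only with the C5 ester on its own ring face, so C5 becomes a defined stereocentre with the lactone carbonyl (the future side-chain carbon) cis to O-1 and to the epoxide; a cis-epoxy alkoxide cannot undergo Payne rearrangement.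

Step 6
Reactants: 13 lactone benzyl ester
Product: 14 3,4-epoxy-4-methyl-7-oxo-6-oxabicyclo[3.2.1]octane-1-carboxylic acid
Conditions: H2 (1 atm), Pd/C (10 wt %), EtOAc, rt
Reagents that add atoms: none
Why: Hydrogenolysis cleaves only the benzyl ester (trialkyl epoxide and lactone are inert), and the bridgehead acid cannot decarboxylate because its position forbids enolisation.

Step 7
Reactants: 14 bridgehead acid
Product: 16 3,4-epoxy-4-methyl-6-oxabicyclo[3.2.1]octan-7-one, via thiohydroxamate ester 15 (not isolated)
Conditions: N-hydroxypyridine-2-thione, DCC, DMAP (cat.), CH2Cl2, 0 °C, dark; then t-BuSH, visible light, rt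
Reagents that add atoms: none
Why: Barton reductive decarboxylation gives a bridgehead radical that can take hydrogen from the thiol only on the face vacated by CO2, so C5–H forms with enforced retention and the C5 carbonyl carbon stays cis to the epoxide.

Step 8
Reactants: 16 bridged lactone
Product: 18 5-acetyl-2,3-epoxy-2-methylcyclohexan-1-ol (hydroxyl, epoxide oxygen and acetyl all cis), via lithium hemiketal alkoxide 17 (not isolated)
Conditions: MeLi (1.05 equiv), THF, −78 °C; AcOH, −78 °C
Reagents that add atoms: methyllithium, [Li]C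
Why: Mono-addition of an organolithium to a lactone stops at the tetrahedral adduct 17 at −78 °C, which collapses to the methyl ketone only on protonation; C5 is not acidic before ring opening and no base remains afterwards.

Step 9
Reactants: 18 hydroxy ketone
Product: 19 5-acetyl-2,3-epoxy-2-methyl-1-(triethylsilyloxy)cyclohexane
Conditions: Et3SiCl, imidazole, DMF, 0 °C → rt
Reagents that add atoms: chlorotriethylsilane, CC[Si](Cl)(CC)CC
Why: Silylation of the C1 hydroxyl of the open hydroxy ketone (in equilibrium with its bridged hemiketal) with a silyl chloride and imidazole does not enolise the ketone, so C5 is kept.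

Step 10
Reactants: 19 silyl ether ketone
Product: 21 1-[2,3-epoxy-2-methyl-1-(triethylsilyloxy)cyclohex-5-yl]vinyl trifluoromethanesulfonate, via potassium enolate 20 (not isolated)
Conditions: KN(SiMe3)2, THF, −78 °C; PhNTf2, −78 → 0 °C
Reagents that add atoms: N-phenylbis(trifluoromethanesulfonimide), O=S(=O)(N(c1ccccc1)S(=O)(=O)C(F)(F)F)C(F)(F)F
Why: Kinetic deprotonation of the unhindered methyl group and O-triflation of the enolate (enol triflate formation) gives the terminal alkenyl triflate without touching the tertiary C5–H.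

Step 11
Reactants: 22 4-methylpent-3-en-1-ol
Product: 23 4-methylpent-3-enal
Conditions: DMP (1,1,1-triacetoxy-1,1-dihydro-1,2-benziodoxol-3(1H)-one), CH2Cl2, 0 °C → rt
Reagents that add atoms: none
Why: Periodinane oxidation under neutral conditions gives the β,γ-unsaturated aldehyde without migration of the double bond into conjugation; it is used directly.

Step 12
Reactants: 21 alkenyl triflate; 23 4-methylpent-3-enal
Product: 25 (S)-2-[2,3-epoxy-2-methyl-1-(triethylsilyloxy)cyclohex-5-yl]-6-methylhepta-1,5-dien-3-ol, via alkenylchromium species 24 (not isolated)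
Conditions: CrCl2 (3 equiv) as its complex with a chiral oxazoline–sulfonamide ligand, NiCl2 (1 mol %), THF, rt
Reagents that add atoms: 4-methylpent-3-enal (23), CC(C)=CCC=O
Why: Nozaki–Hiyama–Kishi reaction (oxidative addition of the triflate to zerovalent nickel, transmetalation to trivalent chromium, chemoselective addition to the aldehyde) tolerates epoxide and silyl ether, and the C1′ (S) centre is set by the chiral ligand on chromium, the ligand enantiomer being chosen for this sense.

Step 13
Reactants: 26 angelic acid
Product: 27 (Z)-2-methylbut-2-enoic 2,4,6-trichlorobenzoic anhydride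
Conditions: 2,4,6-trichlorobenzoyl chloride, Et3N, toluene, rt; Et3NHCl filtered off under argon; filtrate kept cold as a toluene stock solution
Reagents that add atoms: 2,4,6-trichlorobenzoyl chloride, O=C(Cl)c1c(Cl)cc(Cl)cc1Cl
Why: Acylation of the triethylammonium carboxylate by the hindered aroyl chloride (first stage of the Yamaguchi esterification) gives the mixed anhydride without a nucleophilic catalyst that could add to the angelate and isomerise it to the tiglate, and one batch serves both esterifications (steps 14 and 18).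

Step 14
Reactants: 25 allylic alcohol; 27 mixed anhydride
Product: 28 C1′ angelate of 25
Conditions: 27 (toluene solution, excess), toluene, 80 °C
Reagents that add atoms: mixed anhydride (27), C/C=C(/C)C(=O)OC(=O)c1c(Cl)cc(Cl)cc1Cl
Why: Yamaguchi-type esterification in which the secondary allylic alcohol attacks the less hindered angeloyl carbonyl of the mixed anhydride, run without a nucleophilic catalyst so that the (Z)-angelate is not isomerised to the tiglate.

Step 15
Reactants: 28 angelate silyl ether
Product: 29 C1′ angelate with free C1 hydroxyl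
Conditions: HF·pyridine, pyridine/THF, 0 °C → rt
Reagents that add atoms: none
Why: Buffered fluoride cleavage of the triethylsilyl ether leaves angelate, epoxide and both alkenes intact.

Step 16
Reactants: 29 epoxy alcohol
Product: 30 6-deoxy target: C1′ angelate of the 2,3-epoxy-2-methylcyclohexanone
Conditions: DMP, CH2Cl2, rt
Reagents that add atoms: none
Why: Periodinane oxidation converts the secondary epoxy alcohol into the α,β-epoxy ketone under neutral conditions and removes the relay stereocentre C1.

Step 17
Reactants: 30 epoxy ketone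
Product: 32 6-hydroxy ketone (hydroxyl trans to the C5 side chain), via potassium enolate 31 (not isolated)
Conditions: KN(SiMe3)2 (1.05 equiv), THF, −78 °C; 2-(phenylsulfonyl)-3-phenyloxaziridine, −78 °C; AcOH
Reagents that add atoms: 2-(phenylsulfonyl)-3-phenyloxaziridine, O=S(=O)(c1ccccc1)N1OC1c1ccccc1
Why: Enolate oxidation with an N-sulfonyloxaziridine occurs at C6, the only enolisable side (C2 is quaternary), and the oxidant should approach anti to the adjacent C5 substituent, giving the trans (also the more stable diequatorial) C5/C6 relationship.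

Step 18
Reactants: 32 6-hydroxy ketone; 27 mixed anhydride
Product: 33 CNP0271744.2 (target)
Conditions: 27 (toluene solution, excess), toluene, 60 °C
Reagents that add atoms: mixed anhydride (27), C/C=C(/C)C(=O)OC(=O)c1c(Cl)cc(Cl)cc1Cl
Why: Yamaguchi-type esterification of the α-hydroxy ketone with the mixed anhydride under essentially neutral conditions installs the second angelate without epoxide opening or angelate isomerisation, and C6 keeps its more stable trans configuration.

**Compound list**
1 | (S)-2-hydroxybut-3-en-1-yl 4-methylbenzenesulfonate | C=C[C@H](O)COS(=O)(=O)c1ccc(C)cc1 | starting material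
2 | (S)-2-[(tert-butyldimethylsilyl)oxy]but-3-en-1-yl 4-methylbenzenesulfonate | C=C[C@H](O[Si](C)(C)C(C)(C)C)COS(=O)(=O)c1ccc(C)cc1 | intermediate
3 | dibenzyl malonate | O=C(CC(=O)OCc1ccccc1)OCc1ccccc1 | starting material
4 | sodium dibenzyl malonate | [Na+].O=C([CH-]C(=O)OCc1ccccc1)OCc1ccccc1 | intermediate (not isolated)
5 | dibenzyl (R)-2-{2-[(tert-butyldimethylsilyl)oxy]but-3-en-1-yl}malonate | C=C[C@H](O[Si](C)(C)C(C)(C)C)CC(C(=O)OCc1ccccc1)C(=O)OCc1ccccc1 | intermediate
6 | dibenzyl (R)-2-{2-[(tert-butyldimethylsilyl)oxy]-3-oxobutyl}malonate | CC(=O)[C@H](O[Si](C)(C)C(C)(C)C)CC(C(=O)OCc1ccccc1)C(=O)OCc1ccccc1 | intermediate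
7 | diphenyl(vinyl)sulfonium trifluoromethanesulfonate | C=C[S+](c1ccccc1)c1ccccc1.[O-]S(=O)(=O)C(F)(F)F | starting material
8 | malonate carbanion of 6 as its DBU-H+ salt | CC(=O)[C@H](O[Si](C)(C)C(C)(C)C)C[C-](C(=O)OCc1ccccc1)C(=O)OCc1ccccc1.C1CCC2=[NH+]CCCN2CC1 | intermediate (not isolated)
9 | sulfonium ylide: 6 with a 2-(diphenylsulfonio)ethan-2-ide chain on the malonate carbon | CC(=O)[C@H](O[Si](C)(C)C(C)(C)C)CC(C[CH-][S+](c1ccccc1)c1ccccc1)(C(=O)OCc1ccccc1)C(=O)OCc1ccccc1 | intermediate (not isolated)
10 | betaine: dibenzyl 3-(diphenylsulfonio)-4-methyl-4-oxido-5-silyloxycyclohexane-1,1-dicarboxylate, O− and S+ trans-diaxial | O=C(OCc1ccccc1)C1(C(=O)OCc2ccccc2)C[C@@H]([S+](c2ccccc2)c2ccccc2)[C@@]([O-])(C)[C@H](O[Si](C)(C)C(C)(C)C)C1 | intermediate (not isolated)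
11 | dibenzyl 1-[(tert-butyldimethylsilyl)oxy]-2,3-epoxy-2-methylcyclohexane-5,5-dicarboxylate, silyloxy cis to epoxide O (C1 R, C2 S, C3 S) | O=C(OCc1ccccc1)C1(C(=O)OCc2ccccc2)C[C@@H]2O[C@]2(C)[C@H](O[Si](C)(C)C(C)(C)C)C1 | intermediate
12 | dibenzyl 2,3-epoxy-1-hydroxy-2-methylcyclohexane-5,5-dicarboxylate, hydroxyl cis to epoxide O | O=C(OCc1ccccc1)C1(C(=O)OCc2ccccc2)C[C@@H]2O[C@]2(C)[C@H](O)C1 | intermediate (not isolated)
13 | benzyl 3,4-epoxy-4-methyl-7-oxo-6-oxabicyclo[3.2.1]octane-1-carboxylate | O=C(OCc1ccccc1)[C@]12C[C@@H]3O[C@]3(C)[C@H](OC1=O)C2 | intermediate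
14 | 3,4-epoxy-4-methyl-7-oxo-6-oxabicyclo[3.2.1]octane-1-carboxylic acid | OC(=O)[C@]12C[C@@H]3O[C@]3(C)[C@H](OC1=O)C2 | intermediate
15 | ester of 14 with N-hydroxypyridine-2-thione | O=C(ON1C=CC=CC1=S)[C@]12C[C@@H]3O[C@]3(C)[C@H](OC1=O)C2 | intermediate (not isolated)
16 | 3,4-epoxy-4-methyl-6-oxabicyclo[3.2.1]octan-7-one (epoxide O on the face of the lactone bridge) | [C@H]12C[C@@H]3O[C@]3(C)[C@H](OC1=O)C2 | intermediate
17 | lithium 3,4-epoxy-4,7-dimethyl-6-oxabicyclo[3.2.1]octan-7-olate (hemiketal carbon undefined) | [C@H]12C[C@@H]3O[C@]3(C)[C@H](OC1(C)[O-])C2.[Li+] | intermediate (not isolated)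
18 | 5-acetyl-2,3-epoxy-2-methylcyclohexan-1-ol, OH, epoxide O and acetyl all cis | CC(=O)[C@@H]1C[C@@H]2O[C@]2(C)[C@H](O)C1 | intermediate
19 | triethylsilyl ether of 18 | CC(=O)[C@@H]1C[C@@H]2O[C@]2(C)[C@H](O[Si](CC)(CC)CC)C1 | intermediate
20 | potassium enolate of 19 (methyl side) | C=C([O-])[C@@H]1C[C@@H]2O[C@]2(C)[C@H](O[Si](CC)(CC)CC)C1.[K+] | intermediate (not isolated)
21 | 1-[2,3-epoxy-2-methyl-1-(triethylsilyloxy)cyclohex-5-yl]vinyl trifluoromethanesulfonate | C=C(OS(=O)(=O)C(F)(F)F)[C@@H]1C[C@@H]2O[C@]2(C)[C@H](O[Si](CC)(CC)CC)C1 | intermediate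
22 | 4-methylpent-3-en-1-ol | CC(C)=CCCO | starting material
23 | 4-methylpent-3-enal | CC(C)=CCC=O | intermediate
24 | alkenylchromium dichloride from 21 | C=C([Cr](Cl)Cl)[C@@H]1C[C@@H]2O[C@]2(C)[C@H](O[Si](CC)(CC)CC)C1 | intermediate (not isolated)
25 | (S)-2-[2,3-epoxy-2-methyl-1-(triethylsilyloxy)cyclohex-5-yl]-6-methylhepta-1,5-dien-3-ol | C=C([C@H](CC=C(C)C)O)[C@@H]1C[C@@H]2O[C@]2(C)[C@H](O[Si](CC)(CC)CC)C1 | intermediate
26 | angelic acid, (Z)-2-methylbut-2-enoic acid | C/C=C(/C)C(=O)O | starting material
27 | (Z)-2-methylbut-2-enoic 2,4,6-trichlorobenzoic anhydride | C/C=C(/C)C(=O)OC(=O)c1c(Cl)cc(Cl)cc1Cl | intermediate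
28 | C1′ angelate of 25 | C=C([C@H](CC=C(C)C)OC(=O)/C(C)=C\C)[C@@H]1C[C@@H]2O[C@]2(C)[C@H](O[Si](CC)(CC)CC)C1 | intermediate
29 | C1′ angelate with free C1 hydroxyl | C=C([C@H](CC=C(C)C)OC(=O)/C(C)=C\C)[C@@H]1C[C@@H]2O[C@]2(C)[C@H](O)C1 | intermediate
30 | C1′ angelate, 2,3-epoxy-2-methylcyclohexan-1-one (6-deoxy target) | C=C([C@H](CC=C(C)C)OC(=O)/C(C)=C\C)[C@@H]1C[C@@H]2O[C@]2(C)C(=O)C1 | intermediate
31 | potassium enolate of 30 (C1–C6) | C=C([C@H](CC=C(C)C)OC(=O)/C(C)=C\C)[C@@H]1C[C@@H]2O[C@]2(C)C([O-])=C1.[K+] | intermediate (not isolated)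
32 | 6-hydroxy ketone, OH trans to the C5 side chain | C=C([C@H](CC=C(C)C)OC(=O)/C(C)=C\C)[C@@H]1C[C@@H]2O[C@]2(C)C(=O)[C@H]1O | intermediate
33 | CNP0271744.2 | C=C([C@H](CC=C(C)C)OC(=O)/C(C)=C\C)[C@@H]1C[C@@H]2O[C@]2(C)C(=O)[C@H]1OC(=O)/C(C)=C\C | target

Total step count: 18. Longest linear sequence: 16 steps (steps 1–10, 12 and 14–18; step 11 prepares aldehyde 23 and step 13 prepares anhydride 27).

**Steps most likely to fail**

Step 4. What may go wrong is protonation of ylide 9 by DBU-H+ with side reactions of the resulting sulfonium salt, enolisation of the methyl ketone by the ylide, epimerisation at C1 by DBU before ring closure, or incomplete facial selectivity so that the epoxide forms trans to O-1. The fallback builds the ring and the epoxide in separate, known steps. Setting out from 6, C-allylation (NaH, allyl bromide, DMF, 0 °C) would give dibenzyl 2-allyl-2-{(R)-2-[(tert-butyldimethylsilyl)oxy]-3-oxobutyl}malonate F1. Wittig methylenation of the ketone (Ph3P=CH2 from Ph3PCH3Br and KOt-Bu, THF, 0 °C), to which the quaternary malonate and the benzyl esters are inert, would give the 1,7-diene F2. Ring-closing metathesis (second-generation Grubbs catalyst RuCl2(=CHPh)(H2IMes)(PCy3), CH2Cl2, 40 °C) would give the cyclohexene F3, and HF·pyridine the allylic alcohol F4. Hydroxyl-directed epoxidation (VO(acac)2 cat., t-BuOOH, CH2Cl2) delivers oxygen syn to the hydroxyl and should give hydroxy diester 12, which catalytic DBU lactonises to 13, where the route is rejoined.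

Step 12. What may go wrong is poor facial selectivity at the aldehyde (ligand control overridden by the C5 stereocentre) and drift of the β,γ-unsaturated aldehyde into conjugation. The fallback sets out from 21 and 23: the coupling is run without chiral ligand (CrCl2, NiCl2 cat., DMF/THF) and gives 25 together with its C1′ (R) epimer F5. The mixture is oxidised (DMP, CH2Cl2) to the enone F6. Corey–Bakshi–Shibata reduction ((R)-2-methyl-CBS-oxazaborolidine, catecholborane, toluene, −78 °C; the α-substituted alkenyl group acting as the large substituent) should then return the (S)-carbinol 25, where the route is rejoined.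

Step 17. What may go wrong is breakdown of the epoxy-ketone enolate (attack on the oxirane, ring contraction, attack on the side-chain ester) or approach of the oxidant syn to C5. The fallback is a base-free α-acyloxylation through [3,3]-sigmatropic rearrangement of an N-alkyl-O-acylhydroxylamine–ketone adduct. Commercial tert-butyl N-hydroxy-N-methylcarbamate is acylated with 27 (Et3N, CH2Cl2) to give the O-angeloyl carbamate F7, and HCl in dioxane removes the Boc group to give the hydroxylammonium chloride F8. Setting out from 30, treatment with F8 (DMSO, rt to 40 °C) should install the C6 angelate anti to C5 and reach 33 directly, bypassing 32.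

**Further compounds**
F1 | step 4 | dibenzyl 2-allyl-2-{(R)-2-[(tert-butyldimethylsilyl)oxy]-3-oxobutyl}malonate | CC(=O)[C@H](O[Si](C)(C)C(C)(C)C)CC(CC=C)(C(=O)OCc1ccccc1)C(=O)OCc1ccccc1
F2 | step 4 | dibenzyl 2-allyl-2-{(R)-2-[(tert-butyldimethylsilyl)oxy]-3-methylbut-3-en-1-yl}malonate | C=C(C)[C@H](O[Si](C)(C)C(C)(C)C)CC(CC=C)(C(=O)OCc1ccccc1)C(=O)OCc1ccccc1
F3 | step 4 | dibenzyl (R)-5-[(tert-butyldimethylsilyl)oxy]-4-methylcyclohex-3-ene-1,1-dicarboxylate | O=C(OCc1ccccc1)C1(C(=O)OCc2ccccc2)CC=C(C)[C@H](O[Si](C)(C)C(C)(C)C)C1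
F4 | step 4 | dibenzyl (R)-5-hydroxy-4-methylcyclohex-3-ene-1,1-dicarboxylate | O=C(OCc1ccccc1)C1(C(=O)OCc2ccccc2)CC=C(C)[C@H](O)C1
F5 | step 12 | (R)-2-[2,3-epoxy-2-methyl-1-(triethylsilyloxy)cyclohex-5-yl]-6-methylhepta-1,5-dien-3-ol (C1′ epimer of 25) | C=C([C@@H](CC=C(C)C)O)[C@@H]1C[C@@H]2O[C@]2(C)[C@H](O[Si](CC)(CC)CC)C1
F6 | step 12 | 2-[2,3-epoxy-2-methyl-1-(triethylsilyloxy)cyclohex-5-yl]-6-methylhepta-1,5-dien-3-one | C=C(C(=O)CC=C(C)C)[C@@H]1C[C@@H]2O[C@]2(C)[C@H](O[Si](CC)(CC)CC)C1
F7 | step 17 | tert-butyl methyl{[(Z)-2-methylbut-2-enoyl]oxy}carbamate | C/C=C(/C)C(=O)ON(C)C(=O)OC(C)(C)C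
F8 | step 17 | N-methyl-O-[(Z)-2-methylbut-2-enoyl]hydroxylammonium chloride | C/C=C(/C)C(=O)O[NH2+]C.[Cl-]
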